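**Retrosynthetic overview**
- Agecorynin E is a (2S)-flavanone. The C4 carbonyl is traced back to a C4–OEt ether (DDQ oxidation) and the 4'-OH to a benzyl ether (hydrogenolysis).
- Ring C is cut at C2–C3 and C4–C4a: an O1-aryl oxocarbenium ion at C2 takes up ethyl vinyl ether as the C3–C4 unit in a cationic [4+2] (oxa-Povarov) annulation.
- The strategy rests on ring A being a mirror-symmetric 3,4,5-trimethoxyphenoxy unit. Its O1–C8a bond is already in place, and its two equivalent ortho carbons (future C4a) are activated by O1 and by the future 5- and 7-methoxy groups. C2 sits at the aldehyde oxidation level of O-benzylvanillin (ring B).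
- The cation precursor is the bis(3,4,5-trimethoxyphenyl) acetal of O-benzylvanillin, made from the benzal chloride and two equivalents of the phenoxide.
- Rings A and B are bought. Ring C is the only ring formed (step 3), and C2 is set there by a chiral counter-anion.

Key step: step 3

Assumption: which antipode of the chiral acid sends the vinyl ether to the Si face of C2 (giving 2S) cannot be predicted; both antipodes would be screened first, and the steps are written for the one that gives (2S).

**Step 1**
Reactants: 1 4-(benzyloxy)-3-methoxybenzaldehyde (O-benzylvanillin, commercial)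
Product: 2 1-(benzyloxy)-4-(dichloromethyl)-2-methoxybenzene
Conditions: (COCl)2 (1.3 equiv), Ph3PO (15 mol%), CHCl3, rt; volatiles removed under argon, crude used at once
Reagents that add atoms: oxalyl chloride, ClC(=O)C(=O)Cl
Why: Phosphine oxide-catalysed deoxydichlorination (Appel-type, via Ph3PCl2 formed in the flask) should convert ArCHO into ArCHCl2 without free HCl, so the benzyl and methyl aryl ethers are not at risk.

**Step 2**
Reactants: 2 1-(benzyloxy)-4-(dichloromethyl)-2-methoxybenzene; 3 3,4,5-trimethoxyphenol (2.2 equiv)
Product: 6 4-(benzyloxy)-3-methoxybenzaldehyde bis(3,4,5-trimethoxyphenyl) acetal, via sodium 3,4,5-trimethoxyphenoxide 4 (not isolated), via α-chlorobenzyl aryl ether 5 (not isolated)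
Conditions: NaH (2.3 equiv), 15-crown-5 (2.3 equiv), THF, 0 °C; then 2 in THF, 0 °C to rt; 1 M NaOH wash; Et3N-deactivated silica
Reagents that add atoms: none
Why: Double Williamson-type substitution of a benzal chloride by an aryloxide (SN1-like, first through the p-alkoxy-stabilised α-chlorobenzyl cation, then through the oxocarbenium ion from 5) should give the diaryl acetal, the crown-ether-separated phenoxide reacting at oxygen.

**Step 3**
Reactants: 6 4-(benzyloxy)-3-methoxybenzaldehyde bis(3,4,5-trimethoxyphenyl) acetal; 7 ethyl vinyl ether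
Product: 10 (2S,4S)-2-[4-(benzyloxy)-3-methoxyphenyl]-4-ethoxy-5,6,7-trimethoxychroman (2,4-cis), via O-aryl oxocarbenium ion 8 (not isolated), via C4 oxocarbenium ion 9 (not isolated)
Conditions: enantiopure imidodiphosphorimidate (IDPi) Brønsted acid built from two 3,3'-bis[3,5-bis(trifluoromethyl)phenyl]-BINOL units with N-triflyl groups (5 mol%), 7 (3 equiv, syringe pump over 4 h), 5 Å MS, toluene, −60 °C; Et3N quench at −60 °C
Reagents that add atoms: none
Why: Proposed new method: the chiral acid protonates one aryloxy group of 6 and expels 3,4,5-trimethoxyphenol to give the E-configured O1-aryl oxocarbenium ion 8 as a tight ion pair with the confined anion; the CH2 terminus of 7 adds to C2 (C2–C3 bond) to give the ethoxy-stabilised C4 cation 9, and the proton lost on rearomatisation regenerates the acid. The closest known chemistry is the Lewis acid-promoted racemic oxa-Povarov reaction of aryl oxocarbenium ions with alkenes to 2,4-cis-chromans, together with chiral-anion-directed additions of enol ethers to oxocarbenium ions. Ring C closes by a six-membered intramolecular Friedel–Crafts alkylation (6-exo-trig at the C4=O+ carbon) in which the ortho carbon of the aryloxy ring becomes C4a (C4–C4a bond). C2 is set by the chiral anion, which has to shield the Re face of 8 so that 7 adds to the Si face (2S); C4 is set by the substrate through a chair-like closure with the C2 aryl and C4 ethoxy groups pseudo-equatorial (2,4-cis, 4S), and a minor C4 epimer would converge in step 4. The step needs regioselectivity, secured by the polarisation of the vinyl ether and by the mirror symmetry of ring A, and it needs cyclisation to beat chain growth of 7 or capture of 8 by the liberated phenol, secured by the activation of C4a by O1 and the ortho and para methoxy groups, by slow addition of 7, and by excess 7 masking the phenol reversibly as its 1-ethoxyethyl ether. Low temperature and the amine quench should prevent acid-mediated reopening of the C2–O1 bond, which would erode enantiomeric purity.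

**Step 4**
Reactants: 10 (2S,4S)-2-[4-(benzyloxy)-3-methoxyphenyl]-4-ethoxy-5,6,7-trimethoxychroman
Product: 12 (2S)-2-[4-(benzyloxy)-3-methoxyphenyl]-5,6,7-trimethoxychroman-4-one, via C4 hemiketal 11 (not isolated)
Conditions: DDQ (1.2 equiv), CH2Cl2/pH 7 phosphate buffer (10:1), 0 °C to rt
Reagents that add atoms: water, O
Why: DDQ oxidation of an electron-rich benzylic ether (the mechanism of p-methoxybenzyl ether cleavage, known at C4 of 5,7-dialkoxyflavans) should abstract the pseudo-axial C4–H next to the tetra-oxygenated ring A, and water then converts the ethoxy-stabilised cation through hemiketal 11 into the ketone with loss of ethanol; C2 is not touched.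

**Step 5**
Reactants: 12 (2S)-2-[4-(benzyloxy)-3-methoxyphenyl]-5,6,7-trimethoxychroman-4-one
Product: 13 Agecorynin E, (2S)-2-(4-hydroxy-3-methoxyphenyl)-5,6,7-trimethoxychroman-4-one
Conditions: H2 (1 atm), 10% Pd/C, EtOAc, rt, stopped at full conversion
Reagents that add atoms: none
Why: Hydrogenolysis of an aryl benzyl ether under neutral conditions should free the 4'-phenol without opening the flavanone, so the C2 centre is not epimerised by retro-oxa-Michael ring opening.

**Compound list**
1 | 4-(benzyloxy)-3-methoxybenzaldehyde | COc1cc(C=O)ccc1OCc1ccccc1 | starting material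
2 | 1-(benzyloxy)-4-(dichloromethyl)-2-methoxybenzene | COc1cc(C(Cl)Cl)ccc1OCc1ccccc1 | intermediate
3 | 3,4,5-trimethoxyphenol | COc1cc(O)cc(OC)c1OC | starting material
4 | sodium 3,4,5-trimethoxyphenoxide (not isolated) | COc1cc([O-])cc(OC)c1OC.[Na+] | intermediate
5 | 5-{[4-(benzyloxy)-3-methoxyphenyl](chloro)methoxy}-1,2,3-trimethoxybenzene (racemic, not isolated) | COc1cc(OC(Cl)c2ccc(OCc3ccccc3)c(OC)c2)cc(OC)c1OC | intermediate
6 | 4-(benzyloxy)-3-methoxybenzaldehyde bis(3,4,5-trimethoxyphenyl) acetal | COc1cc(OC(Oc2cc(OC)c(OC)c(OC)c2)c2ccc(OCc3ccccc3)c(OC)c2)cc(OC)c1OC | intermediate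
7 | ethyl vinyl ether | C=COCC | starting material
8 | (E)-[4-(benzyloxy)-3-methoxybenzylidene](3,4,5-trimethoxyphenyl)oxonium, ion pair with the catalyst anion (not isolated) | COc1cc(/[O+]=C/c2ccc(OCc3ccccc3)c(OC)c2)cc(OC)c1OC | intermediate
9 | (S)-ethyl[3-[4-(benzyloxy)-3-methoxyphenyl]-3-(3,4,5-trimethoxyphenoxy)propylidene]oxonium, ion pair with the catalyst anion (not isolated) | CC[O+]=CC[C@H](Oc1cc(OC)c(OC)c(OC)c1)c1ccc(OCc2ccccc2)c(OC)c1 | intermediate
10 | (2S,4S)-2-[4-(benzyloxy)-3-methoxyphenyl]-4-ethoxy-5,6,7-trimethoxychroman (2,4-cis) | COc1cc([C@@H]2C[C@H](OCC)c3c(cc(OC)c(OC)c3OC)O2)ccc1OCc1ccccc1 | intermediate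
11 | (2S)-2-[4-(benzyloxy)-3-methoxyphenyl]-4-ethoxy-5,6,7-trimethoxychroman-4-ol (C4 undefined, not isolated) | COc1cc([C@@H]2CC(O)(OCC)c3c(cc(OC)c(OC)c3OC)O2)ccc1OCc1ccccc1 | intermediate
12 | (2S)-2-[4-(benzyloxy)-3-methoxyphenyl]-5,6,7-trimethoxychroman-4-one | COc1cc([C@@H]2CC(=O)c3c(cc(OC)c(OC)c3OC)O2)ccc1OCc1ccccc1 | intermediate
13 | Agecorynin E, (2S)-2-(4-hydroxy-3-methoxyphenyl)-5,6,7-trimethoxychroman-4-one | COc1cc([C@@H]2CC(=O)c3c(cc(OC)c(OC)c3OC)O2)ccc1O | target

**Totals**
Total step count: 5. Longest linear sequence: 5 steps (1 → 2 → 6 → 10 → 12 → 13).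

**Steps most likely to fail**

1. Step 3 (proposed new method). Four processes could defeat it:
   - poor facial discrimination by the chiral anion at C2;
   - acid-initiated chain growth of the vinyl ether instead of ring closure;
   - irreversible C-alkylation of the liberated phenol by the oxocarbenium ion;
   - acid-mediated reopening of the C2–O1 bond, with loss of enantiomeric purity.

   Fallback (known chemistry, sets out from 3, comes back at 12): ring C would be made first and C2 set by conjugate arylation. Compound 3 would be C-acetylated ortho to the hydroxyl (AcOH, BF3·OEt2, 90 °C) to 1-(6-hydroxy-2,3,4-trimethoxyphenyl)ethanone F1. Condensation with N,N-dimethylformamide dimethyl acetal (toluene, 100 °C) should give (E)-3-(dimethylamino)-1-(6-hydroxy-2,3,4-trimethoxyphenyl)prop-2-en-1-one F2, which on treatment with HCl in CH2Cl2 should cyclise to 5,6,7-trimethoxy-4H-chromen-4-one F3. Asymmetric conjugate addition of commercial 4-(benzyloxy)-3-methoxyphenylboronic acid would then give 12, rejoining the route before step 5. Conditions: Pd(OCOCF3)2 (5 mol%), enantiopure 4-tert-butyl-2-(pyridin-2-yl)-4,5-dihydrooxazole (6 mol%, antipode chosen for 2S), NH4PF6, H2O, ClCH2CH2Cl, 60 °C.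

2. Step 4. Hydride abstraction could also occur at C2–H, which is benzylic to the dialkoxy ring B, or at the benzyl ether. The C4 cation could lose a proton to a flav-3-ene and be oxidised further towards a flavylium ion.

   Fallback (sets out from 10, comes back at 12): the oxidation would be split into solvolysis and alcohol oxidation. Dilute aqueous acid (0.1 M HCl, THF/H2O, 0 °C) should exchange the labile C4 ethoxy group for hydroxyl through the ring A-stabilised C4 cation, giving (2S)-2-[4-(benzyloxy)-3-methoxyphenyl]-5,6,7-trimethoxychroman-4-ol F4 as a C4 epimer mixture. Dess–Martin periodinane (NaHCO3, CH2Cl2, rt) would then oxidise this benzylic alcohol to 12.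

3. Step 2. The ambident phenoxide could be benzylated at its ortho carbon instead of at oxygen. The very labile dichloride 2, or the acetal during isolation, could be lost by solvolysis.

   Fallback (sets out from 1, comes back at 6): the two aryloxy groups would be installed one at a time through stable benzotriazole adducts. Aldehyde 1 with 1H-benzotriazole and SOCl2 (CH2Cl2, rt) should give 1-{[4-(benzyloxy)-3-methoxyphenyl](chloro)methyl}-1H-benzotriazole F5. One equivalent of the sodium phenoxide from 3 (NaH, THF, rt) should then give the crystallisable 1-{[4-(benzyloxy)-3-methoxyphenyl](3,4,5-trimethoxyphenoxy)methyl}-1H-benzotriazole F6. A second equivalent of the phenoxide (DMSO, 60–80 °C) should displace benzotriazolide from F6, whose ionisation is assisted by the aryloxy and p-benzyloxyphenyl groups, to give 6.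

**Further compounds**
F1 | step 3 | 1-(6-hydroxy-2,3,4-trimethoxyphenyl)ethanone | CC(=O)c1c(O)cc(OC)c(OC)c1OC
F2 | step 3 | (E)-3-(dimethylamino)-1-(6-hydroxy-2,3,4-trimethoxyphenyl)prop-2-en-1-one | CN(C)/C=C/C(=O)c1c(O)cc(OC)c(OC)c1OC
F3 | step 3 | 5,6,7-trimethoxy-4H-chromen-4-one | COc1cc2occc(=O)c2c(OC)c1OC
F4 | step 4 | (2S)-2-[4-(benzyloxy)-3-methoxyphenyl]-5,6,7-trimethoxychroman-4-ol (C4 epimer mixture) | COc1cc([C@@H]2CC(O)c3c(cc(OC)c(OC)c3OC)O2)ccc1OCc1ccccc1
F5 | step 2 | 1-{[4-(benzyloxy)-3-methoxyphenyl](chloro)methyl}-1H-benzotriazole (racemic) | COc1cc(C(Cl)n2nnc3ccccc32)ccc1OCc1ccccc1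
F6 | step 2 | 1-{[4-(benzyloxy)-3-methoxyphenyl](3,4,5-trimethoxyphenoxy)methyl}-1H-benzotriazole (racemic) | COc1cc(OC(c2ccc(OCc3ccccc3)c(OC)c2)n2nnc3ccccc32)cc(OC)c1OC
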